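**Retrosynthetic overview**

1. Numbering: C1–C23 along the main chain from the ethyl CH3 on pyranone ring A (ring A = C3–C7 + O, ring B = C15–C19 + O). The enabling feature is the C9–C11 anti-1,3-diol dipropionate with the C10 methyl syn to O9 and anti to O11, flanked by C8 (the methine on C7 of ring A) and by the (E)-C12=C13 alkene: an aldol–Tishchenko retron.
2. C10–C11 is made from a ring-A ethyl ketone (C1–C10, C9 carbonyl), a ring-B (E)-2-methyl-enal (C11–C23, C21 acetate already in place) and propanal, which reduces C9 and ends up as the O11 propionate; propionylation of O9 finishes the target.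
3. Both halves come from one building block, 2,6-diethyl-3,5-dimethyl-4-pyranone, by lateral (vinylogous) aldol additions of its ethyl groups to acrolein (C8–C10 and C20–C23 arms) and methacrolein (C11–C14 arm); Sharpless kinetic resolutions fix C8, C14 and C20/C21.
4. The enal arm is unmasked by rhenium-catalysed 1,3-transposition of the methacrolein adduct and MnO2 oxidation.
5. Ring order: the 4-pyranone ring is formed once (step 1, cyclodehydration of a 1,3,5-triketone) and serves as ring A in one half and ring B in the other; no ring is formed afterwards.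

Key step: step 13

Remark: 2,6-diethyl-3,5-dimethyl-4-pyranone is assumed not to be a catalogue chemical and is made in step 1; the lateral aldol additions (steps 2 and 8) are assumed to give separable syn and anti adducts, of which the anti ones are carried on.

**Route**

Step 1
Reactants: 1 pentan-3-one; 2 propanoic anhydride
Product: 4 2,6-diethyl-3,5-dimethyl-4H-pyran-4-one, via triketone 3 (not isolated)
Conditions: polyphosphoric acid, 130 °C; then H2O, Na2CO3
Reagents that add atoms: none
Why: Acid-mediated double α-propionylation of the ketone gives the 1,3,5-triketone, whose enol oxygen closes onto the distal carbonyl (6-exo-trig) and dehydrates, the classical ketone/anhydride 4-pyranone condensation.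

Step 2
Reactants: 4 2,6-diethyl-3,5-dimethyl-4H-pyran-4-one; 5 prop-2-enal
Product: 7 rac-2-ethyl-6-[(2R*,3R*)-3-hydroxypent-4-en-2-yl]-3,5-dimethyl-4H-pyran-4-one (anti racemate), via lithium dienolate 6 (not isolated)
Conditions: LDA (1.1 equiv), THF, −78 °C; 5, −78 °C; aq NH4Cl; chromatography
Reagents that add atoms: none
Why: Lateral deprotonation of an ethyl CH2 and 1,2-addition of the hard lithium dienolate to acrolein (vinylogous aldol) form the C–C bond, but the open transition state is not expected to control the two new centres, so both racemic diastereomers should form, the anti racemate is separated by chromatography and the absolute configuration is set in steps 3 and 4.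

Step 3
Reactants: 7 rac-anti allylic alcohol
Product: 8 2-ethyl-6-[(2S,3S)-3-hydroxypent-4-en-2-yl]-3,5-dimethyl-4H-pyran-4-one
Conditions: Ti(OiPr)4 (20 mol%), L-(+)-DIPT (28 mol%), TBHP (0.6 equiv), 4 Å MS, CH2Cl2, −20 °C
Reagents that add atoms: none
Why: Sharpless kinetic resolution of a secondary allylic alcohol, in which the L-(+)-tartrate catalyst epoxidises the (2R,3R) enantiomer (carbinol hydrogen on the face of oxygen delivery) much faster and leaves the (2S,3S) alcohol with both centres defined through the carbinol.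

Step 4
Reactants: 7 rac-anti allylic alcohol
Product: 9 2-ethyl-6-[(2R,3R)-3-hydroxypent-4-en-2-yl]-3,5-dimethyl-4H-pyran-4-one
Conditions: Ti(OiPr)4 (20 mol%), D-(−)-DIPT (28 mol%), TBHP (0.6 equiv), 4 Å MS, CH2Cl2, −20 °C
Reagents that add atoms: none
Why: The same Sharpless kinetic resolution with the antipodal tartrate consumes the (2S,3S) enantiomer and leaves the (2R,3R) alcohol, whose C2 becomes C8 of the target.

Step 5
Reactants: 9 (2R,3R)-allylic alcohol
Product: 10 2-ethyl-6-[(2R,3R)-3-hydroxypentan-2-yl]-3,5-dimethyl-4H-pyran-4-one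
Conditions: H2 (1 atm), RhCl(PPh3)3 (5 mol%), toluene/EtOH, 23 °C
Reagents that add atoms: none
Why: Homogeneous rhodium-catalysed hydrogenation saturates the monosubstituted vinyl group and leaves the tetrasubstituted pyranone double bonds, the carbinol and both stereocentres untouched.

Step 6
Reactants: 10 (2R,3R)-saturated alcohol
Product: 11 2-ethyl-3,5-dimethyl-6-[(2S)-3-oxopentan-2-yl]-4H-pyran-4-one
Conditions: Dess–Martin periodinane (1.3 equiv), CH2Cl2, 0 °C; used at once
Reagents that add atoms: none
Why: Dess–Martin oxidation under non-basic conditions gives the ethyl ketone and should keep C8, because allylic strain with the ring C6 methyl holds H8 near the plane of the ring and of the new carbonyl, the geometry that makes α-methyl β-dicarbonyl stereocentres kinetically non-acidic (the descriptor changes to S only through CIP priorities).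

Step 7
Reactants: 8 (2S,3S)-allylic alcohol
Product: 12 2-ethyl-6-[(2S,3S)-3-hydroxypentan-2-yl]-3,5-dimethyl-4H-pyran-4-one
Conditions: H2 (1 atm), RhCl(PPh3)3 (5 mol%), toluene/EtOH, 23 °C
Reagents that add atoms: none
Why: Homogeneous rhodium-catalysed hydrogenation turns the vinyl group into the C22–C23 ethyl group without touching C20, C21 or the ring.

Step 8
Reactants: 12 (2S,3S)-saturated alcohol; 13 2-methylprop-2-enal
Product: 15 2-[(2S,3S)-3-hydroxypentan-2-yl]-6-[(2R*,3S*)-3-hydroxy-4-methylpent-4-en-2-yl]-3,5-dimethyl-4H-pyran-4-one (anti arm; both absolute senses), via dilithio dienolate 14 (not isolated)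
Conditions: LDA (2.3 equiv), THF, −78 °C; 13, −78 °C; aq NH4Cl; chromatography
Reagents that add atoms: none
Why: The first equivalent of base forms the C21 alkoxide, the second removes a proton from the CH2 of the remaining ethyl group (the tertiary C20–H next to the alkoxide is slower), and the dienolate adds 1,2 to methacrolein (vinylogous aldol) without control of the two new centres, so the anti-configured pair is separated from the syn pair and resolved in step 9.

Step 9
Reactants: 15 anti-arm diastereomer pair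
Product: 16 2-[(2S,3S)-3-hydroxypentan-2-yl]-6-[(2S,3R)-3-hydroxy-4-methylpent-4-en-2-yl]-3,5-dimethyl-4H-pyran-4-one
Conditions: Ti(OiPr)4 (20 mol%), L-(+)-DIPT (28 mol%), TBHP (0.6 equiv), 4 Å MS, CH2Cl2, −20 °C
Reagents that add atoms: none
Why: Sharpless kinetic resolution acts only on the allylic carbinol of the new arm, where the L-(+)-tartrate catalyst epoxidises the (2R,3S)-arm isomer and leaves the isomer whose lateral carbon has the C14 configuration of the target, while the non-allylic C21 hydroxyl is inert.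

Step 10
Reactants: 16 (2S,3R)-arm diol
Product: 17 2-[(2S,3E)-5-hydroxy-4-methylpent-3-en-2-yl]-6-[(2S,3S)-3-hydroxypentan-2-yl]-3,5-dimethyl-4H-pyran-4-one
Conditions: Ph3SiOReO3 (5 mol%), Et2O, 0 °C
Reagents that add atoms: none
Why: Rhenium(VII)-oxo-catalysed 1,3-transposition of the allylic alcohol ([3,3] shift of the perrhenate ester through a chair with the C14 substituent equatorial) should drain into the trisubstituted (E)-alkene bearing the primary hydroxyl and does not touch C14.

Step 11
Reactants: 17 primary allylic alcohol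
Product: 18 (2E,4S)-4-{6-[(2S,3S)-3-hydroxypentan-2-yl]-3,5-dimethyl-4-oxo-4H-pyran-2-yl}-2-methylpent-2-enal
Conditions: activated MnO2 (excess), CH2Cl2, 23 °C
Reagents that add atoms: none
Why: Allylic oxidation with MnO2 converts only the primary allylic alcohol into the (E)-enal and leaves the saturated secondary C21 hydroxyl.

Step 12
Reactants: 18 hydroxy enal
Product: 19 (2S,3S)-2-{3,5-dimethyl-6-[(2S,3E)-4-methyl-5-oxopent-3-en-2-yl]-4-oxo-4H-pyran-2-yl}pentan-3-yl acetate
Conditions: Ac2O, pyridine, DMAP (catalytic), CH2Cl2, 0 °C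
Reagents that add atoms: acetic anhydride, CC(=O)OC(C)=O
Why: DMAP-catalysed acylation of the only hydroxyl installs the C21 acetate before the propionates, so the three esters never need to be told apart.

Step 13
Reactants: 11 ring-A ethyl ketone; 19 ring-B enal acetate; 20 propanal
Product: 24 (8R,9R,10R,11R,12E,14S,20S,21S)-21-acetoxy-9-hydroxy-11-propanoyloxy bis-pyranone (the target lacking the O9 propanoyl group), via enol borinate 21 (not isolated), via boron aldolate 22 (not isolated), via hydroxy ketone 23 (not isolated)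
Conditions: 11 (1.2 equiv), Cy2BCl (1.5 equiv), Me2NEt (1.8 equiv), Et2O, −78 → 0 °C; 19, −78 → −20 °C; H2NCH2CH2OH (1.5 equiv), 0 °C, filter under Ar, evaporate; 20 (8 equiv), SmI2 (30 mol%), THF, −10 °C
Reagents that add atoms: none
Why: Proposed new method: a one-flask crossed aldol–Tishchenko with two different aldehydes, relayed from boron to samarium, in which amine-assisted enolisation of the Cy2BCl-complexed ketone at C10 gives (E)-enol borinate 21, a chair (Zimmerman–Traxler) addition to enal 19 gives boron aldolate 22, 2-aminoethanol sequesters boron as its N,O-chelate and frees β-hydroxy ketone 23, and the Sm(III) alkoxide formed from SmI2 and propanal binds the O11 hemiacetal of propanal and the C9 carbonyl so that hydride shifts intramolecularly to C9 while the oxidised propanal stays on O11 as the propionate. The closest known reaction types are the tandem aldol–Tishchenko of lithium enolates with a single aldehyde, the (E)-boron anti-aldol of α-methyl β-keto imides and other α-chiral ethyl ketones, and the Evans–Tishchenko reduction; the relay is proposed because a reversible lithium aldol would let the enolate cross over to propanal, whereas boron aldolates do not undergo retro-aldol. No ring is closed. C10 and C11 are set anti by the (E)-enolate geometry in the chair, their absolute sense by C8 (H8 eclipses the enolate double bond and the enal approaches the face anti to the C8 methyl, as with the β-keto imides, giving the 8,10-anti relation), and C9 is set anti to O11 by the bicyclic chair of the hydride transfer, which is also the Felkin–Anh mode with respect to C8. The step needs enolisation at C10 rather than at C8 or at a lateral position of either pyranone and no erosion of C8 or C14, which should be secured by the allylic strain that keeps H8 in the plane of ring A and the carbonyl, by the kinetic preference of Cy2BCl/amine for the unhindered ketone CH2, and by the enal having no α-hydrogen.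

Step 14
Reactants: 24 C9 alcohol; 2 propanoic anhydride
Product: 25 [(2R,3R,4R,5R,6E,8S)-2-(6-ethyl-3,5-dimethyl-4-oxo-4H-pyran-2-yl)-8-{6-[(2S,3S)-3-acetoxypentan-2-yl]-3,5-dimethyl-4-oxo-4H-pyran-2-yl}-4,6-dimethylnon-6-ene-3,5-diyl] dipropanoate (target)
Conditions: 2 (3 equiv), DMAP (0.2 equiv), pyridine, CH2Cl2, 23 → 40 °C
Reagents that add atoms: none
Why: DMAP-catalysed acyl transfer to the remaining hindered secondary C9 hydroxyl gives the second propionate, and any earlier 1,3-acyl shift between O9 and O11 is harmless because both oxygens end as propionates.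

**Compound list**

1 | pentan-3-one | CCC(=O)CC | starting material
2 | propanoic anhydride | CCC(=O)OC(=O)CC | starting material
3 | 4,6-dimethylnonane-3,5,7-trione | CCC(=O)C(C)C(=O)C(C)C(=O)CC | intermediate (not isolated)
4 | 2,6-diethyl-3,5-dimethyl-4H-pyran-4-one | CCc1oc(CC)c(C)c(=O)c1C | intermediate
5 | prop-2-enal (acrolein) | C=CC=O | starting material
6 | lithium 2-ethyl-6-ethylidene-3,5-dimethyl-6H-pyran-4-olate (lateral dienolate of 4) | CCC1=C(C)C(O[Li])=C(C)C(=CC)O1 | intermediate (not isolated)
7 | rac-2-ethyl-6-[(2R*,3R*)-3-hydroxypent-4-en-2-yl]-3,5-dimethyl-4H-pyran-4-one (anti racemate, both enantiomers given) | O[C@@H](C=C)[C@H](C)c1oc(CC)c(C)c(=O)c1C.O[C@H](C=C)[C@@H](C)c1oc(CC)c(C)c(=O)c1C | intermediate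
8 | 2-ethyl-6-[(2S,3S)-3-hydroxypent-4-en-2-yl]-3,5-dimethyl-4H-pyran-4-one | O[C@@H](C=C)[C@H](C)c1oc(CC)c(C)c(=O)c1C | intermediate
9 | 2-ethyl-6-[(2R,3R)-3-hydroxypent-4-en-2-yl]-3,5-dimethyl-4H-pyran-4-one | O[C@H](C=C)[C@@H](C)c1oc(CC)c(C)c(=O)c1C | intermediate
10 | 2-ethyl-6-[(2R,3R)-3-hydroxypentan-2-yl]-3,5-dimethyl-4H-pyran-4-one | O[C@H](CC)[C@@H](C)c1oc(CC)c(C)c(=O)c1C | intermediate
11 | 2-ethyl-3,5-dimethyl-6-[(2S)-3-oxopentan-2-yl]-4H-pyran-4-one (ring-A ethyl ketone, C1–C10) | CCC(=O)[C@@H](C)c1oc(CC)c(C)c(=O)c1C | intermediate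
12 | 2-ethyl-6-[(2S,3S)-3-hydroxypentan-2-yl]-3,5-dimethyl-4H-pyran-4-one | O[C@@H](CC)[C@H](C)c1oc(CC)c(C)c(=O)c1C | intermediate
13 | 2-methylprop-2-enal (methacrolein) | CC(=C)C=O | starting material
14 | dilithio species of 12 (C21 alkoxide, lateral dienolate of the ethyl group) | [Li]O[C@@H](CC)[C@H](C)C1=C(C)C(O[Li])=C(C)C(=CC)O1 | intermediate (not isolated)
15 | 2-[(2S,3S)-3-hydroxypentan-2-yl]-6-[(2R*,3S*)-3-hydroxy-4-methylpent-4-en-2-yl]-3,5-dimethyl-4H-pyran-4-one (the two anti-arm diastereomers) | O[C@@H](C(C)=C)[C@H](C)c1oc([C@@H](C)[C@H](CC)O)c(C)c(=O)c1C.O[C@H](C(C)=C)[C@@H](C)c1oc([C@@H](C)[C@H](CC)O)c(C)c(=O)c1C | intermediate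
16 | 2-[(2S,3S)-3-hydroxypentan-2-yl]-6-[(2S,3R)-3-hydroxy-4-methylpent-4-en-2-yl]-3,5-dimethyl-4H-pyran-4-one | O[C@@H](C(C)=C)[C@H](C)c1oc([C@@H](C)[C@H](CC)O)c(C)c(=O)c1C | intermediate
17 | 2-[(2S,3E)-5-hydroxy-4-methylpent-3-en-2-yl]-6-[(2S,3S)-3-hydroxypentan-2-yl]-3,5-dimethyl-4H-pyran-4-one | OC/C(C)=C/[C@H](C)c1oc([C@@H](C)[C@H](CC)O)c(C)c(=O)c1C | intermediate
18 | (2E,4S)-4-{6-[(2S,3S)-3-hydroxypentan-2-yl]-3,5-dimethyl-4-oxo-4H-pyran-2-yl}-2-methylpent-2-enal | O=C/C(C)=C/[C@H](C)c1oc([C@@H](C)[C@H](CC)O)c(C)c(=O)c1C | intermediate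
19 | (2S,3S)-2-{3,5-dimethyl-6-[(2S,3E)-4-methyl-5-oxopent-3-en-2-yl]-4-oxo-4H-pyran-2-yl}pentan-3-yl acetate (ring-B enal, C11–C23) | O=C/C(C)=C/[C@H](C)c1oc([C@@H](C)[C@H](CC)OC(C)=O)c(C)c(=O)c1C | intermediate
20 | propanal | CCC=O | starting material
21 | (E)-enol dicyclohexylborinate of 11 (C9–OBCy2, C9=C10) | C/C=C(/OB(C1CCCCC1)C1CCCCC1)[C@@H](C)c1oc(CC)c(C)c(=O)c1C | intermediate (not isolated)
22 | O11-dicyclohexylboryl aldolate (C9 ketone) | O=C([C@@H](C)[C@@H](OB(C1CCCCC1)C1CCCCC1)/C(C)=C/[C@H](C)c1oc([C@@H](C)[C@H](CC)OC(C)=O)c(C)c(=O)c1C)[C@@H](C)c1oc(CC)c(C)c(=O)c1C | intermediate (not isolated)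
23 | (8S,10S,11R,12E,14S,20S,21S)-21-acetoxy-11-hydroxy-9-oxo bis-pyranone (β-hydroxy ketone) | O=C([C@@H](C)[C@@H](O)/C(C)=C/[C@H](C)c1oc([C@@H](C)[C@H](CC)OC(C)=O)c(C)c(=O)c1C)[C@@H](C)c1oc(CC)c(C)c(=O)c1C | intermediate (not isolated)
24 | (8R,9R,10R,11R,12E,14S,20S,21S)-21-acetoxy-9-hydroxy-11-propanoyloxy bis-pyranone | O[C@H]([C@@H](C)[C@@H](OC(=O)CC)/C(C)=C/[C@H](C)c1oc([C@@H](C)[C@H](CC)OC(C)=O)c(C)c(=O)c1C)[C@@H](C)c1oc(CC)c(C)c(=O)c1C | intermediate
25 | [(2R,3R,4R,5R,6E,8S)-2-(6-ethyl-3,5-dimethyl-4-oxo-4H-pyran-2-yl)-8-{6-[(2S,3S)-3-acetoxypentan-2-yl]-3,5-dimethyl-4-oxo-4H-pyran-2-yl}-4,6-dimethylnon-6-ene-3,5-diyl] dipropanoate | CCC(=O)O[C@H]([C@@H](C)[C@@H](OC(=O)CC)/C(C)=C/[C@H](C)c1oc([C@@H](C)[C@H](CC)OC(C)=O)c(C)c(=O)c1C)[C@@H](C)c1oc(CC)c(C)c(=O)c1C | target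

**Count and risks**

Total step count: 14. Longest linear sequence: 11 steps (1, 2, 3, 7, 8, 9, 10, 11, 12, 13, 14).

Steps most likely to fail:

1. Step 13 (Proposed new method). What may go wrong: deprotonation at a lateral position of a boron-complexed pyranone instead of C10, or a sluggish hand-over from boron to samarium that leaves time for retro-aldol and epimerisation at C8 before the hydride shift. The fallback sets out from 11 and 19 and uses known chemistry only. The Cy2BCl/Me2NEt anti-aldol is run on its own and worked up oxidatively (MeOH, pH 7 buffer, H2O2), and the β-hydroxy ketone 23 is isolated. It is then reduced with Me4NBH(OAc)3 in MeCN/AcOH at −30 °C (Evans–Saksena hydroxyl-directed, intramolecular hydride delivery) to the 9,11-anti diol F1. Both hydroxyls of the anti diol F1 are propionylated with 2, DMAP and pyridine, which comes back to the route at 25.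

2. Step 8. What may go wrong: retro-aldol of the C21 lithium alkoxide, metalation at C20 instead of the ethyl CH2, or conjugate addition to methacrolein. The fallback sets out from 12. The C21 hydroxyl is silylated (TBSOTf, 2,6-lutidine, CH2Cl2) to give the silyl ether F2. Lateral lithiation with LDA (1.1 equiv) and addition to 13 give the silyl-protected anti-arm adducts F3 after chromatography. Desilylation with TBAF in THF comes back to the route at 15.

3. Step 10. What may go wrong: ionisation of the allylic perrhenate with loss of the (E)-geometry or elimination toward ring B, or an equilibrium that stops short of the primary alcohol. The fallback sets out from 16. Both hydroxyls are acetylated (Ac2O, DMAP, pyridine) to the diacetate F4. A PdCl2(MeCN)2-catalysed [3,3] shift of the allylic acetate in THF gives the primary (E)-allylic acetate F5. Selective methanolysis of the primary allylic acetate (K2CO3, MeOH, 0 °C) gives the allylic alcohol F6, which keeps the C21 acetate. MnO2 oxidation of F6 comes back to the route at 19, so steps 11 and 12 are not needed.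

Further compounds
F1 | step 13 | (8R,9R,10R,11R,12E,14S,20S,21S)-21-acetoxy-9,11-dihydroxy bis-pyranone (anti diol) | O[C@H]([C@@H](C)[C@@H](O)/C(C)=C/[C@H](C)c1oc([C@@H](C)[C@H](CC)OC(C)=O)c(C)c(=O)c1C)[C@@H](C)c1oc(CC)c(C)c(=O)c1C
F2 | step 8 | 2-[(2S,3S)-3-(tert-butyldimethylsilyloxy)pentan-2-yl]-6-ethyl-3,5-dimethyl-4H-pyran-4-one | CC(C)(C)[Si](C)(C)O[C@@H](CC)[C@H](C)c1oc(CC)c(C)c(=O)c1C
F3 | step 8 | 2-[(2S,3S)-3-(tert-butyldimethylsilyloxy)pentan-2-yl]-6-[(2R*,3S*)-3-hydroxy-4-methylpent-4-en-2-yl]-3,5-dimethyl-4H-pyran-4-one (the two anti-arm diastereomers) | CC(C)(C)[Si](C)(C)O[C@@H](CC)[C@H](C)c1oc([C@@H](C)[C@@H](O)C(C)=C)c(C)c(=O)c1C.CC(C)(C)[Si](C)(C)O[C@@H](CC)[C@H](C)c1oc([C@H](C)[C@H](O)C(C)=C)c(C)c(=O)c1C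
F4 | step 10 | (2S,3R)-2-{6-[(2S,3S)-3-acetoxypentan-2-yl]-3,5-dimethyl-4-oxo-4H-pyran-2-yl}-4-methylpent-4-en-3-yl acetate | CC(=O)O[C@@H](C(C)=C)[C@H](C)c1oc([C@@H](C)[C@H](CC)OC(C)=O)c(C)c(=O)c1C
F5 | step 10 | (2E,4S)-4-{6-[(2S,3S)-3-acetoxypentan-2-yl]-3,5-dimethyl-4-oxo-4H-pyran-2-yl}-2-methylpent-2-en-1-yl acetate | CC(=O)OC/C(C)=C/[C@H](C)c1oc([C@@H](C)[C@H](CC)OC(C)=O)c(C)c(=O)c1C
F6 | step 10 | (2S,3S)-2-{6-[(2S,3E)-5-hydroxy-4-methylpent-3-en-2-yl]-3,5-dimethyl-4-oxo-4H-pyran-2-yl}pentan-3-yl acetate | OC/C(C)=C/[C@H](C)c1oc([C@@H](C)[C@H](CC)OC(C)=O)c(C)c(=O)c1C
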